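## Analysis of the target

The target is a biflavanoid. An upper 7,8,3',4'-tetrahydroxyflavan-3-ol unit is joined through its C4 to C6 of a lower 7,8,4'-trihydroxyflavan-3,4-diol unit; each unit has a pyrogallol-type ring A fused to a pyran ring C that carries aryl ring B at C2. There are six stereocentres. In the upper unit C2 is R, C3 is R and C4 is S: the 2-aryl and 3-hydroxyl groups are cis and the C4–C6 bond is trans to the 3-hydroxyl. In the lower unit C2, C3 and C4 are all R, with aryl, 3-OH and 4-OH all cis. The two triads are separated by the lower ring A, so neither can pass its configuration to the other. Sensitive points are the ten hydroxyls (two pyrogallol rings and a catechol that oxidise in air under base), the lower C4 carbinol (benzylic and para to O7, so it ionises in acid and can be hydrogenolysed) and the acid-labile, doubly benzylic C4–C6 bond. The synthesis is hard because a 7,8-dioxygenated ring A is a weak nucleophile with two free sites (C5 and C6), so cation–arene coupling at the upper C4 has neither the rate nor the site control known for phloroglucinol units, and because both cis arrangements are the less stable ones. The strategy rests on the substitution pattern of the lower ring A: C4a and C6 bear carbon, C5 bears hydrogen, and C7, C8 and C8a bear oxygen. This is the pattern formed when a trioxygenated four-carbon diene (C6–C7–C8–C8a) adds to a two-carbon terminal alkynone (C5, C4a) and the adduct aromatises.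

## Retrosynthetic reasoning

**27 from 26.** Nine O–benzyl bonds are cut last. Benzyl survives aqueous base, amide bases, silyl triflate and dilute acid, and one neutral hydrogenolysis frees everything at once. The lower C4 hydroxyl is left free in 26, so no ether has to be cleaved at that doubly activated benzylic carbon.

**26 from 24 (through 25).** The C2–H, C3–H and C4–H bonds of the lower ring C are cut, which flattens the three lower stereocentres into the pyranone of 24. Syn addition of hydrogen to a flavonol ether is the one process that gives the all-cis triad directly. The forward reaction must choose one face of a flat ring under catalyst control, because the upper unit is too far away to help.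

**24 from 20 and 21 (through 23 and 22).** The lower ring C is opened at O1–C2 and C3–O (oxidative cyclisation of chalcone 22) and at C2=C3 (aldol condensation). This leads to the ortho-hydroxyacetophenone 20 and aldehyde 21. Ring B and C2 arrive in one cheap building block and no stereochemistry is at stake. The forward steps need a free chelated phenol at C8a and base stability elsewhere.

**20 from 19.** The O7 benzyl group is removed. In the forward sense O7 must be alkylated in preference to the chelated O8a.

**19 from 16 and 17.** This is the key disconnection: lower ring A is cut at C5–C6 and C4a–C8a. Cutting the ring rather than the C4–C6 bond keeps the link between the units as an ordinary bond from the upper C4 to a side-chain carbon of diene 16, so no electrophilic substitution of a pyrogallol ring is needed. The two-carbon partner 17 brings C5, C4a and the acetyl group that later becomes C4 and C3 of ring C. The forward cycloaddition must have one regiochemistry and must aromatise by loss of the methoxy group while C8a keeps its oxygen.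

**16 from 15 (through 14).** Two O–Si bonds are cut, returning the diene to β-keto ester 15. Forward, two successive enolisations must place the flavanyl group on the outward position of the diene.

**15 from 8 and 13.** The bond between the upper C4 and the chain is cut, giving a benzylic cation equivalent (alcohol 8) and the parent bis(silyloxy)diene 13 as a vinylogous enolate. C4 of 8 ionises easily (para to O7, ortho to O1), and attack trans to the 3-benzyloxy group on the cyclic cation is the best-established way to set this centre. Using 13 brings the whole four-carbon, trioxygenated chain in one bond formation.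

**13 from 9 and 10 (through 12 and 11).** Two O–Si bonds and the C2–C3 bond of keto ester 11 are cut, leading to ester 9 and amide 10. The benzyloxy group of 9 becomes O8 of the lower ring A.

**8 from 6 (through 7).** As in the lower unit, the C–H bonds at C2, C3 and C4 are cut back to flavonol ether 6. Only C2 and C3 are carried into the target. The C4 hydroxyl left by the reduction is the leaving group needed for the bond to 13, so the chalcone carbonyl oxygen serves twice.

**6 from 1 and 3 (through 5, 4 and 2).** The upper ring C is opened as in the lower unit (C3–O and O1–C2, then C2=C3) and two benzyl ethers are removed. This ends at acetophenone 1 and aldehyde 3; the 7,8-dioxygenation of the upper ring A is bought with 1.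

## Alternatives that were turned down

**Alternative 1:** This plan leaves the C4–C6 bond and all six stereocentres in place. It opens the upper ring C at O1–C8a and removes the C8 oxygen of the upper ring A, so the precursor is an acyclic C2 carbinol with fluorine at the future C8a and hydrogen at the future C8. In the forward step a hindered lithium amide would take the proton flanked by fluorine and the C7 ether. Loss of fluoride would give the C8–C8a aryne, the C2 alkoxide would add at C8a and close ring C, and the aryl anion left at C8 would be caught by a borate ester to give boronic acid A1, later oxidised to the phenol.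
- For it: one aryne delivers both O1 and O8 with regiochemical certainty, C2 keeps its configuration (only the O–aryl bond is made), and the step is late and convergent, with the lower unit complete as its acetonide.
- Against it: the substrate must hold upper C2, C3 and C4 as an open-chain triad with the whole lower unit on C4. The C4–C6 bond and three contiguous centres must therefore be made earlier without a ring to guide them, which moves the real difficulty upstream. The amide base meets nine benzyl ethers and the doubly benzylic C4–H next to the reacting ring, so competing metalation, epimerisation at C4 and β-elimination of the C3 ether are real threats. A1 still needs C–B oxidation, and its acetonide must come off in acid, in which the lower C4 carbinol ionises.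
- Comparison: it is stronger on late-stage convergence and equal in never leaving ring A oxygenation to chance. The chosen route offers instead an interflavan bond made by a trans-selective substitution on a rigid ring, a ring synthesis run without strong base near the stereocentres, and an upper 7,8-dioxygenation taken from a purchased acetophenone.

**Alternative 2:** Here the upper ring C is cut at C4–C4a. The precursor is an aryl ether at C2 (the aryl group being the future upper ring A) with a C3–C4 epoxide whose C4 already carries the future lower ring A as a brominated tris(benzyloxy)phenyl group. Acid activation would open the epoxide at the benzylic C4, the free carbon ortho to the ether oxygen (para to O7) would attack there, and the six-membered ring would close with release of the C3 hydroxyl to give A2.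
- For it: like the chosen plan, it makes the interflavan bond an ordinary C–C bond before any ring is closed on it. It takes both rings A from simple arenes, with no de novo ring synthesis and no silyloxydienes, and on this simplicity of materials it is as strong or stronger. If the opening is concerted, the 3,4-trans relationship follows from the epoxide geometry.
- Against it: C4 carries a trialkoxyphenyl group, so the epoxide is likely to open to a free, planar benzylic cation. That loses the stereospecificity and opens the way to a hydride shift to the ketone. The substrate needs an enantiopure epoxide next to a configured benzylic aryl ether, which costs several stereocontrolled steps. A2 stops at a bromoarene, from which the lower ring C (three carbons, ring B, three stereocentres) has still to be built, with the C8a oxygen to be freed selectively among three benzyl ethers on one ring.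
- Comparison: the chosen route delivers, in the ring-forming step itself, the acetyl group and free chelated phenol that lead to ring C in two standard steps. It sets upper C4 by attack on a cyclic cation with an understood facial bias, not by the fate of an epoxide.

**Alternative 3:** This plan concerns the other end of the molecule. The lower ring C is cut at O1–C2, C3–C4 and C4–O, leading back to a salicylaldehyde on the lower ring A (already bearing the upper unit), an alcohol and a Z-configured alkenylboronate. Under a chiral Brønsted acid the aldehyde and the alcohol would give a 4-alkoxy ortho-quinone methide. Its hetero-[4+2] addition to the alkenylboronate would close ring C and give A3 with C2, C3 and C4 set at once; the C–B bond would be oxidised afterwards with retention.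
- For it: three stereocentres and a ring in one convergent step, cis C2/C3 guaranteed by alkene geometry and suprafacial addition, and no hydrogenation of a flat flavonol on a large intermediate. In step economy for the lower triad it is clearly stronger than the four steps used here.
- Against it: an alkenylboronate is a weak partner for an ortho-quinone methide, which prefers electron-rich alkenes. The chiral acid must control both the absolute face and the endo mode that puts the C4 ether cis to C3, within a three-component equilibrium that includes acetal formation. The C4 oxygen ends as a benzyl ether on a doubly activated benzylic carbon, and hydrogenolysis may break the C4–O bond instead of the O–benzyl bond, which would erase the 4-hydroxyl. The plan presupposes the salicylaldehyde, so it does not say how the C4–C6 bond and the lower ring A are made.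
- Comparison: the chosen route answers that open question directly, leaves lower C4 as a free hydroxyl that never has to be unmasked, and relies for the cis triad on syn hydrogen addition to a flavonol, the classical stereochemical model of this series.

Key step: step 12

## Remarks before the steps

- Assumption: the (R,R)-configured carbene ligand named in steps 5 and 17 is taken to deliver hydrogen to the face that leads to the 2R,3R series; if it serves the other face, its (S,S) antipode is used in both steps.
- Convention: U stands for the upper unit, 3,7,8-tris(benzyloxy)-2-[3,4-bis(benzyloxy)phenyl]chroman-4-yl, with 2R,3R configuration (2-aryl and 3-benzyloxy cis) and the bond from C4 trans to the 3-benzyloxy group (4β, the arrangement that is 4S in the target).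
- The enol ether and ketene acetal geometries of 12, 13 and 14, the C1=C2 geometry of 16, the chain α-carbon of 15 and the two sp3 ring carbons of 18 are undefined and of no consequence.

## Route

Step 1
Reactants: 1 gallacetophenone
Product: 2 1-[3,4-bis(benzyloxy)-2-hydroxyphenyl]ethanone
Conditions: BnBr (2.1 equiv), K2CO3, DMF, 25 °C
Reagents that add atoms: benzyl bromide, BrCc1ccccc1
Why: Williamson ether synthesis; the 2-hydroxyl is hydrogen-bonded to the acetyl oxygen and is the least reactive, so two equivalents of halide should stop at the 3,4-dibenzyl ether.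

Step 2
Reactants: 2 1-[3,4-bis(benzyloxy)-2-hydroxyphenyl]ethanone; 3 3,4-bis(benzyloxy)benzaldehyde
Product: 4 (E)-1-[3,4-bis(benzyloxy)-2-hydroxyphenyl]-3-[3,4-bis(benzyloxy)phenyl]prop-2-en-1-one
Conditions: KOH (50% aq), EtOH/THF, 25 °C
Reagents that add atoms: none
Why: Claisen–Schmidt condensation; the aldehyde cannot enolise and dehydration of the aldol is driven by conjugation, so the E-enone should form under thermodynamic control.

Step 3
Reactants: 4 (E)-1-[3,4-bis(benzyloxy)-2-hydroxyphenyl]-3-[3,4-bis(benzyloxy)phenyl]prop-2-en-1-one
Product: 5 7,8-bis(benzyloxy)-2-[3,4-bis(benzyloxy)phenyl]-3-hydroxychromen-4-one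
Conditions: H2O2 (30% aq), NaOH (2 M aq), MeOH/THF, 0 → 25 °C
Reagents that add atoms: hydrogen peroxide, OO
Why: Algar–Flynn–Oyamada oxidation: alkaline peroxide oxidises the enone, the 2'-phenoxide closes the six-membered ring (there is no 6'-substituent to divert it to an aurone) and further oxidation gives the aromatic pyranone.

Step 4
Reactants: 5 7,8-bis(benzyloxy)-2-[3,4-bis(benzyloxy)phenyl]-3-hydroxychromen-4-one
Product: 6 3,7,8-tris(benzyloxy)-2-[3,4-bis(benzyloxy)phenyl]chromen-4-one
Conditions: BnBr, K2CO3, DMF, 50 °C
Reagents that add atoms: benzyl bromide, BrCc1ccccc1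
Why: O-alkylation of the acidic flavonol 3-hydroxyl; the ether removes the proton that would quench the basic hydrogenation catalyst and gives O3 the group it keeps to the end.

Step 5
Reactants: 6 3,7,8-tris(benzyloxy)-2-[3,4-bis(benzyloxy)phenyl]chromen-4-one
Product: 8 (2R,3R,4R)-3,7,8-tris(benzyloxy)-2-[3,4-bis(benzyloxy)phenyl]chroman-4-ol, via cis-3-benzyloxyflavanone 7 (not isolated)
Conditions: H2 (100 bar), [Ru(cod)(2-methylallyl)2] (5 mol%), 1,3-bis[(R)-1-(1-naphthyl)ethyl]-4,5-dihydroimidazolium tetrafluoroborate (10 mol%), KOtBu (15 mol%), toluene, 40 °C; then NaBH4, THF/MeOH, 0 °C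
Reagents that add atoms: none
Why: Proposed new method: the chiral Ru–carbene catalyst that hydrogenates flavones and chromones enantioselectively is applied to a 3-alkoxyflavone, whose C2=C3 bond is tetrasubstituted; syn addition of H2 to the face chosen by the ligand should set C2 and C3 together (aryl and benzyloxy cis, ketone 7), and NaBH4 then attacks C4 of 7 opposite the axial 3-benzyloxy group to give all-cis 8 (only C2 and C3 of 8 reach the target, C4 becomes the leaving group); the closest known reaction types are the Ru–carbene asymmetric hydrogenation of 2-substituted chromones and flavones and the classical heterogeneous all-cis hydrogenation of flavonols.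

Step 6
Reactants: 9 methyl (benzyloxy)acetate; 10 N-methoxy-N-methylacetamide
Product: 11 methyl 2-(benzyloxy)-3-oxobutanoate
Conditions: LiN(iPr)2, THF, −78 °C; then 10, −78 → −20 °C; NH4Cl (aq)
Reagents that add atoms: none
Why: Crossed Claisen-type C-acylation: the preformed lithium enolate of 9 adds to the N-methoxy-N-methylamide and the chelated tetrahedral adduct survives until the quench, so neither over-addition nor proton transfer to the product should interfere.

Step 7
Reactants: 11 methyl 2-(benzyloxy)-3-oxobutanoate
Product: 12 methyl 2-(benzyloxy)-3-(trimethylsilyloxy)but-2-enoate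
Conditions: Me3SiCl, Et3N, toluene, 25 °C
Reagents that add atoms: chlorotrimethylsilane, C[Si](C)(C)Cl
Why: O-silylation of the β-keto ester enol under amine base, the first stage of the standard preparation of 1-alkoxy-1,3-bis(silyloxy)dienes.

Step 8
Reactants: 12 methyl 2-(benzyloxy)-3-(trimethylsilyloxy)but-2-enoate
Product: 13 2-(benzyloxy)-1-methoxy-1,3-bis(trimethylsilyloxy)buta-1,3-diene
Conditions: LiN(iPr)2, THF, −78 °C; then Me3SiCl, −78 → 0 °C
Reagents that add atoms: chlorotrimethylsilane, C[Si](C)(C)Cl
Why: γ-Deprotonation of the vinylogous ester by the hindered amide and O-silylation of the dienolate, the second stage of the standard bis(silyloxy)diene synthesis; 13 is moisture-sensitive and is used without chromatography.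

Step 9
Reactants: 8 (2R,3R,4R)-3,7,8-tris(benzyloxy)-2-[3,4-bis(benzyloxy)phenyl]chroman-4-ol; 13 2-(benzyloxy)-1-methoxy-1,3-bis(trimethylsilyloxy)buta-1,3-diene
Product: 15 methyl 2-(benzyloxy)-3-oxo-4-U-butanoate, via silyl enol ether 14 (not isolated)
Conditions: 13 (3 equiv), Me3SiOTf (0.3 equiv), CH2Cl2, −78 → −30 °C; then 1 M HCl, THF, 0 °C
Reagents that add atoms: none
Why: Vinylogous Mukaiyama-type substitution: after in situ silylation of the hydroxyl by excess 13, the silyl triflate ionises C4 to a cation stabilised by O1 and the para 7-benzyloxy group, and the unsubstituted terminal carbon of 13, its most nucleophilic and least hindered site, attacks the half-chair cation opposite the cis 2-aryl and 3-benzyloxy groups, which sets C4 (4β, 3,4-trans); acidic work-up hydrolyses the first-formed 14 so that 15 can be chromatographed.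

Step 10
Reactants: 15 methyl 2-(benzyloxy)-3-oxo-4-U-butanoate
Product: 14 methyl 2-(benzyloxy)-4-U-3-(trimethylsilyloxy)but-2-enoate
Conditions: Me3SiCl, Et3N, toluene, 25 °C
Reagents that add atoms: chlorotrimethylsilane, C[Si](C)(C)Cl
Why: Same enol silylation as in step 7; 14, first met as the unpurified primary product of step 9, is now made from pure 15 and carried on crude.

Step 11
Reactants: 14 methyl 2-(benzyloxy)-4-U-3-(trimethylsilyloxy)but-2-enoate
Product: 16 (3Z)-2-(benzyloxy)-1-methoxy-4-U-1,3-bis(trimethylsilyloxy)buta-1,3-diene
Conditions: LiN(iPr)2, THF, −78 °C; then Me3SiCl, −78 → 0 °C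
Reagents that add atoms: chlorotrimethylsilane, C[Si](C)(C)Cl
Why: Same γ-deprotonation and O-silylation as in step 8; the flavanyl group should sit cis to the silyloxy group (Z) because the other geometry pushes it against the fully substituted C2, and this outward position leaves the diene free to reach the s-cis conformation.

Step 12
Reactants: 16 (3Z)-2-(benzyloxy)-1-methoxy-4-U-1,3-bis(trimethylsilyloxy)buta-1,3-diene; 17 3-butyn-2-one
Product: 19 1-[3-(benzyloxy)-2,4-dihydroxy-5-U-phenyl]ethanone, via cyclohexadiene cycloadduct 18 (not isolated)
Conditions: 17 (3 equiv), toluene, −78 → 25 °C (45 °C if slow); then 1 M HCl, THF, 25 °C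
Reagents that add atoms: none
Why: This is a Diels–Alder addition of an electron-rich 1-alkoxy-1,3-bis(silyloxy)diene to an alkynone followed by aromatisation, a known route to acylated resorcinols. The silyl enol ether terminus of 16 (future C6), which carries the largest HOMO coefficient, bonds to the unsubstituted β-carbon of 17 (C5) and the ketene acetal carbon (C8a) bonds to the acetyl-bearing carbon (C4a); in the stepwise limit this is a Mukaiyama–Michael addition followed by closure of the allenolate onto the silyloxycarbenium ion, with the same outcome. Lower ring A is thus closed as a six-membered carbocycle in a [4+2] mode that forms C5–C6 and C4a–C8a. Adduct 18 has two sp3 ring carbons (C6 and C8a) whose configuration does not matter, because acid removes the methoxy group of the mixed ketal at C8a together with H6 and cleaves both silyl ethers, which aromatises the ring to 19. No stereocentre is created that survives, and upper C2, C3 and C4 are untouched because C4 carries no leaving group and is not enolisable. The one regiochemistry needed is secured by the donor pattern of the diene (three oxygens pushing towards C6) matched against the acceptor polarity of the ynone. The reactive s-cis diene needed is allowed by the outward (Z) position of the flavanyl group. C8a keeps its oxygen because protonation and loss of the more basic methoxy oxygen is preferred over loss of the silyloxy group.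

Step 13
Reactants: 19 1-[3-(benzyloxy)-2,4-dihydroxy-5-U-phenyl]ethanone
Product: 20 1-[3,4-bis(benzyloxy)-2-hydroxy-5-U-phenyl]ethanone
Conditions: BnBr (1.1 equiv), K2CO3, DMF, 25 °C
Reagents that add atoms: benzyl bromide, BrCc1ccccc1
Why: Williamson etherification with one equivalent of halide; the C8a hydroxyl is hydrogen-bonded to the acetyl carbonyl, whereas the C7 hydroxyl para to the acetyl group is the more acidic and should be alkylated selectively in spite of its two ortho neighbours.

Step 14
Reactants: 20 1-[3,4-bis(benzyloxy)-2-hydroxy-5-U-phenyl]ethanone; 21 4-(benzyloxy)benzaldehyde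
Product: 22 (E)-1-[3,4-bis(benzyloxy)-2-hydroxy-5-U-phenyl]-3-[4-(benzyloxy)phenyl]prop-2-en-1-one
Conditions: KOH (50% aq), EtOH/THF, 25 °C
Reagents that add atoms: none
Why: Claisen–Schmidt condensation of the methyl ketone with a non-enolisable aldehyde should give the E-chalcone; the fully etherified upper unit has no base-labile site.

Step 15
Reactants: 22 (E)-1-[3,4-bis(benzyloxy)-2-hydroxy-5-U-phenyl]-3-[4-(benzyloxy)phenyl]prop-2-en-1-one
Product: 23 7,8-bis(benzyloxy)-2-[4-(benzyloxy)phenyl]-3-hydroxy-6-U-chromen-4-one
Conditions: H2O2 (30% aq), NaOH (2 M aq), MeOH/THF, 0 → 25 °C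
Reagents that add atoms: hydrogen peroxide, OO
Why: Algar–Flynn–Oyamada oxidative cyclisation as in step 3; the ring position next to the carbonyl-bearing carbon (C5 of the flavonoid) is unsubstituted, which favours the flavonol over the aurone.

Step 16
Reactants: 23 7,8-bis(benzyloxy)-2-[4-(benzyloxy)phenyl]-3-hydroxy-6-U-chromen-4-one
Product: 24 3,7,8-tris(benzyloxy)-2-[4-(benzyloxy)phenyl]-6-U-chromen-4-one
Conditions: BnBr, K2CO3, DMF, 50 °C
Reagents that add atoms: benzyl bromide, BrCc1ccccc1
Why: O-alkylation of the acidic 3-hydroxyl as in step 4, giving the neutral hydrogenation substrate and the last of the nine benzyl ethers.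

Step 17
Reactants: 24 3,7,8-tris(benzyloxy)-2-[4-(benzyloxy)phenyl]-6-U-chromen-4-one
Product: 26 (2R,3R,4R)-3,7,8-tris(benzyloxy)-2-[4-(benzyloxy)phenyl]-6-U-chroman-4-ol, via cis-3-benzyloxyflavanone 25 (not isolated)
Conditions: H2 (100 bar), [Ru(cod)(2-methylallyl)2] (5 mol%), 1,3-bis[(R)-1-(1-naphthyl)ethyl]-4,5-dihydroimidazolium tetrafluoroborate (10 mol%), KOtBu (15 mol%), toluene, 40 °C; then NaBH4, THF/MeOH, 0 °C
Reagents that add atoms: none
Why: Proposed new method: the same Ru–carbene hydrogenation as in step 5, now with the catalyst alone deciding the face because the upper unit is too remote to bias it; syn addition of H2 to the β-face of C2=C3 should set lower C2 and C3 (cis, ketone 25) and NaBH4 attack on C4 opposite the axial 3-benzyloxy group sets lower C4, giving the all-cis 2R,3R,4R triad; the closest known reaction types are the Ru–carbene asymmetric hydrogenation of flavones and the heterogeneous all-cis hydrogenation of flavonols.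

Step 18
Reactants: 26 (2R,3R,4R)-3,7,8-tris(benzyloxy)-2-[4-(benzyloxy)phenyl]-6-U-chroman-4-ol
Product: 27 CNP0174688.1 (target: upper 2R,3R,4S flavan-3-ol joined C4 to C6 of the lower 2R,3R,4R flavan-3,4-diol)
Conditions: H2 (1 bar), Pd(OH)2/C, THF/MeOH, 25 °C
Reagents that add atoms: none
Why: Catalytic hydrogenolysis of seven aryl and two secondary alkyl benzyl ethers under neutral conditions; the free lower C4 carbinol is benzylic but needs acid to ionise and should survive if the reaction is stopped when the last ether is gone, and no stereocentre is touched.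

## Compound list

1 | gallacetophenone, 1-(2,3,4-trihydroxyphenyl)ethanone | CC(=O)c1ccc(O)c(O)c1O | starting material
2 | 1-[3,4-bis(benzyloxy)-2-hydroxyphenyl]ethanone | CC(=O)c1ccc(OCc9ccccc9)c(OCc9ccccc9)c1O | intermediate
3 | 3,4-bis(benzyloxy)benzaldehyde | O=Cc1ccc(OCc9ccccc9)c(OCc9ccccc9)c1 | starting material
4 | (E)-1-[3,4-bis(benzyloxy)-2-hydroxyphenyl]-3-[3,4-bis(benzyloxy)phenyl]prop-2-en-1-one | O=C(/C=C/c1ccc(OCc9ccccc9)c(OCc9ccccc9)c1)c1ccc(OCc9ccccc9)c(OCc9ccccc9)c1O | intermediate
5 | 7,8-bis(benzyloxy)-2-[3,4-bis(benzyloxy)phenyl]-3-hydroxychromen-4-one | O=c1c(O)c(-c2ccc(OCc9ccccc9)c(OCc9ccccc9)c2)oc2c(OCc9ccccc9)c(OCc9ccccc9)ccc12 | intermediate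
6 | 3,7,8-tris(benzyloxy)-2-[3,4-bis(benzyloxy)phenyl]chromen-4-one | O=c1c(OCc9ccccc9)c(-c2ccc(OCc9ccccc9)c(OCc9ccccc9)c2)oc2c(OCc9ccccc9)c(OCc9ccccc9)ccc12 | intermediate
7 | (2R,3S)-3,7,8-tris(benzyloxy)-2-[3,4-bis(benzyloxy)phenyl]chroman-4-one (2,3-cis) | O=C4c5ccc(OCc9ccccc9)c(OCc9ccccc9)c5O[C@H](c5ccc(OCc9ccccc9)c(OCc9ccccc9)c5)[C@@H]4OCc9ccccc9 | intermediate
8 | (2R,3R,4R)-3,7,8-tris(benzyloxy)-2-[3,4-bis(benzyloxy)phenyl]chroman-4-ol (all-cis) | O[C@@H]4c5ccc(OCc9ccccc9)c(OCc9ccccc9)c5O[C@H](c5ccc(OCc9ccccc9)c(OCc9ccccc9)c5)[C@@H]4OCc9ccccc9 | intermediate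
9 | methyl (benzyloxy)acetate | COC(=O)COCc1ccccc1 | starting material
10 | N-methoxy-N-methylacetamide | CON(C)C(C)=O | starting material
11 | methyl 2-(benzyloxy)-3-oxobutanoate | COC(=O)C(OCc1ccccc1)C(C)=O | intermediate
12 | methyl 2-(benzyloxy)-3-(trimethylsilyloxy)but-2-enoate | COC(=O)C(OCc1ccccc1)=C(C)O[Si](C)(C)C | intermediate
13 | 2-(benzyloxy)-1-methoxy-1,3-bis(trimethylsilyloxy)buta-1,3-diene | COC(O[Si](C)(C)C)=C(OCc1ccccc1)C(=C)O[Si](C)(C)C | intermediate
14 | methyl 2-(benzyloxy)-4-U-3-(trimethylsilyloxy)but-2-enoate | COC(=O)C(OCc9ccccc9)=C(O[Si](C)(C)C)C[C@H]4c5ccc(OCc9ccccc9)c(OCc9ccccc9)c5O[C@H](c5ccc(OCc9ccccc9)c(OCc9ccccc9)c5)[C@@H]4OCc9ccccc9 | intermediate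
15 | methyl 2-(benzyloxy)-3-oxo-4-U-butanoate | COC(=O)C(OCc9ccccc9)C(=O)C[C@H]4c5ccc(OCc9ccccc9)c(OCc9ccccc9)c5O[C@H](c5ccc(OCc9ccccc9)c(OCc9ccccc9)c5)[C@@H]4OCc9ccccc9 | intermediate
16 | (3Z)-2-(benzyloxy)-1-methoxy-4-U-1,3-bis(trimethylsilyloxy)buta-1,3-diene | COC(O[Si](C)(C)C)=C(OCc9ccccc9)/C(O[Si](C)(C)C)=C/[C@H]4c5ccc(OCc9ccccc9)c(OCc9ccccc9)c5O[C@H](c5ccc(OCc9ccccc9)c(OCc9ccccc9)c5)[C@@H]4OCc9ccccc9 | intermediate
17 | 3-butyn-2-one | CC(=O)C#C | starting material
18 | 1-[5-(benzyloxy)-6-methoxy-3-U-4,6-bis(trimethylsilyloxy)cyclohexa-1,4-dien-1-yl]ethanone | COC1(O[Si](C)(C)C)C(C(C)=O)=CC([C@H]4c5ccc(OCc9ccccc9)c(OCc9ccccc9)c5O[C@H](c5ccc(OCc9ccccc9)c(OCc9ccccc9)c5)[C@@H]4OCc9ccccc9)C(O[Si](C)(C)C)=C1OCc9ccccc9 | intermediate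
19 | 1-[3-(benzyloxy)-2,4-dihydroxy-5-U-phenyl]ethanone | CC(=O)c3cc([C@H]4c5ccc(OCc9ccccc9)c(OCc9ccccc9)c5O[C@H](c5ccc(OCc9ccccc9)c(OCc9ccccc9)c5)[C@@H]4OCc9ccccc9)c(O)c(OCc9ccccc9)c3O | intermediate
20 | 1-[3,4-bis(benzyloxy)-2-hydroxy-5-U-phenyl]ethanone | CC(=O)c3cc([C@H]4c5ccc(OCc9ccccc9)c(OCc9ccccc9)c5O[C@H](c5ccc(OCc9ccccc9)c(OCc9ccccc9)c5)[C@@H]4OCc9ccccc9)c(OCc9ccccc9)c(OCc9ccccc9)c3O | intermediate
21 | 4-(benzyloxy)benzaldehyde | O=Cc1ccc(OCc2ccccc2)cc1 | starting material
22 | (E)-1-[3,4-bis(benzyloxy)-2-hydroxy-5-U-phenyl]-3-[4-(benzyloxy)phenyl]prop-2-en-1-one | O=C(/C=C/c1ccc(OCc9ccccc9)cc1)c3cc([C@H]4c5ccc(OCc9ccccc9)c(OCc9ccccc9)c5O[C@H](c5ccc(OCc9ccccc9)c(OCc9ccccc9)c5)[C@@H]4OCc9ccccc9)c(OCc9ccccc9)c(OCc9ccccc9)c3O | intermediate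
23 | 7,8-bis(benzyloxy)-2-[4-(benzyloxy)phenyl]-3-hydroxy-6-U-chromen-4-one | O=c1c(O)c(-c2ccc(OCc9ccccc9)cc2)oc2c(OCc9ccccc9)c(OCc9ccccc9)c(cc12)[C@H]4c5ccc(OCc9ccccc9)c(OCc9ccccc9)c5O[C@H](c5ccc(OCc9ccccc9)c(OCc9ccccc9)c5)[C@@H]4OCc9ccccc9 | intermediate
24 | 3,7,8-tris(benzyloxy)-2-[4-(benzyloxy)phenyl]-6-U-chromen-4-one | O=c1c(OCc9ccccc9)c(-c2ccc(OCc9ccccc9)cc2)oc2c(OCc9ccccc9)c(OCc9ccccc9)c(cc12)[C@H]4c5ccc(OCc9ccccc9)c(OCc9ccccc9)c5O[C@H](c5ccc(OCc9ccccc9)c(OCc9ccccc9)c5)[C@@H]4OCc9ccccc9 | intermediate
25 | (2R,3S)-3,7,8-tris(benzyloxy)-2-[4-(benzyloxy)phenyl]-6-U-chroman-4-one (2,3-cis) | O(Cc9ccccc9)c1ccc([C@H]2Oc3c(cc([C@H]4c5ccc(OCc9ccccc9)c(OCc9ccccc9)c5O[C@H](c5ccc(OCc9ccccc9)c(OCc9ccccc9)c5)[C@@H]4OCc9ccccc9)c(OCc9ccccc9)c3OCc9ccccc9)C(=O)[C@H]2OCc9ccccc9)cc1 | intermediate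
26 | (2R,3R,4R)-3,7,8-tris(benzyloxy)-2-[4-(benzyloxy)phenyl]-6-U-chroman-4-ol (all-cis) | O(Cc9ccccc9)c1ccc([C@H]2Oc3c(cc([C@H]4c5ccc(OCc9ccccc9)c(OCc9ccccc9)c5O[C@H](c5ccc(OCc9ccccc9)c(OCc9ccccc9)c5)[C@@H]4OCc9ccccc9)c(OCc9ccccc9)c3OCc9ccccc9)[C@@H](O)[C@H]2OCc9ccccc9)cc1 | intermediate
27 | CNP0174688.1, upper (2R,3R,4S)-7,8,3',4'-tetrahydroxyflavan-3-ol joined C4 to C6 of lower (2R,3R,4R)-7,8,4'-trihydroxyflavan-3,4-diol | Oc1ccc([C@H]2Oc3c(cc([C@H]4c5ccc(O)c(O)c5O[C@H](c5ccc(O)c(O)c5)[C@@H]4O)c(O)c3O)[C@@H](O)[C@H]2O)cc1 | target

## Step count and least certain steps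

Total step count: 18. Longest linear sequence: 15 steps (steps 1–5 and 9–18); steps 6–8 are a three-step side branch.

**Step 17 (new method, the riskiest).**
- What may go wrong: the tetrasubstituted, electron-rich C2=C3 bond of a very large substrate may not turn over on the Ru–carbene catalyst, the catalyst may discriminate the two faces poorly, or the catalytic base may epimerise C3 of the cis ketone before the borohydride stage. Flavonol ethers are more hindered and more electron-rich than the flavones on which this catalyst type is known to work, and nothing in the substrate helps the catalyst.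
- Fallback with known chemistry, setting out from 24 and coming back at 26: 24 is hydrogenated over a heterogeneous achiral catalyst (H2, PtO2, THF/EtOAc), the classical way from flavonols and their ethers to 2,3-cis-3,4-cis diols. This gives 26 together with its lower-unit (2S,3S,4S) all-cis diastereomer F1. The two are diastereomers because the upper unit is enantiopure; they are separated by chromatography and 26 goes on to step 18.

**Step 5 (new method).**
- What may go wrong: the same failure to turn over or to discriminate the faces, here on the small flavonol ether 6. It costs only cheap material, and the step serves as the model for step 17.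
- Fallback with known chemistry, setting out from 6 and coming back at 15: heterogeneous hydrogenation of 6 (H2, PtO2) gives the racemic all-cis alcohol, that is 8 and its enantiomer F2. Acylation with (1S)-camphanic chloride (pyridine, DMAP) gives the 4-O-camphanate of 8, F3, and the diastereomeric camphanate F4, which are separated by crystallisation or chromatography. F3 then takes the place of 8 in step 9, with the camphanate as the leaving group at C4, and gives 15.

**Step 12 (key step).**
- What may go wrong: protodesilylation of diene 16 by the acidic acetylenic hydrogen or adventitious water, slow cycloaddition because of the bulky secondary substituent at the reacting terminus, conjugate addition without ring closure, or aromatisation by loss of the silyloxy instead of the methoxy group. The site and geometry of enolisation in step 11 belong to the same risk.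
- Fallback, setting out from 8 and coming back at 20: the cation generated from 8 (Me3SiOTf or BF3·OEt2) is trapped by gallacetophenone 1 in a Friedel–Crafts alkylation at its C5, the only position activated by two hydroxyls (ortho to the 4-OH, para to the 2-OH). This gives 1-(2,3,4-trihydroxy-5-U-phenyl)ethanone F5. Benzylation of its two non-chelated hydroxyls (BnBr, K2CO3) gives 20. This gives up the de novo ring and leans on the modest nucleophilicity of an acylpyrogallol, which is why it is the reserve and not the plan.

**Step 9.**
- What may go wrong: loss of H3 from the C4 cation to a flav-3-ene enol ether, attack through the internal carbon of 13, or protodesilylation of 13 by the free hydroxyl before ionisation. The cation is hindered and 13 is a bulky, acid-sensitive nucleophile.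
- Fallback, setting out from 8 and coming back at 15: substitution with the small commercial ketene silyl acetal 1-(tert-butyldimethylsilyloxy)-1-methoxyethene gives methyl 2-U-acetate F6 with the same trans selectivity. LiOH gives 2-U-acetic acid F7, carbonyldiimidazole gives the acyl imidazole F8, and C-acylation of the lithium enolate of 9 (two equivalents) gives 15.

**Step 18.**
- What may go wrong: hydrogenolysis of the lower benzylic C4–O bond once the ring is free and electron-rich, stalling at the two secondary benzyl ethers, or air oxidation of the pyrogallol rings during isolation.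
- Fallback, setting out from 23 and coming back at 27: the benzyl ethers are removed before the C4 carbinol exists, by hydrogenolysis of flavonol 23 (H2, Pd(OH)2/C) to the fully debenzylated flavonol F9. Heterogeneous hydrogenation of F9 (H2, PtO2, EtOH), the classical all-cis reduction of flavonols, gives 27 together with its lower-unit (2S,3S,4S) diastereomer F10; the two are separated by reversed-phase chromatography.

## Further compounds

F1 | step 17 | lower-unit (2S,3S,4S) all-cis diastereomer of 26 | O(Cc9ccccc9)c1ccc([C@@H]2Oc3c(cc([C@H]4c5ccc(OCc9ccccc9)c(OCc9ccccc9)c5O[C@H](c5ccc(OCc9ccccc9)c(OCc9ccccc9)c5)[C@@H]4OCc9ccccc9)c(OCc9ccccc9)c3OCc9ccccc9)[C@H](O)[C@@H]2OCc9ccccc9)cc1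
F2 | step 5 | (2S,3S,4S)-3,7,8-tris(benzyloxy)-2-[3,4-bis(benzyloxy)phenyl]chroman-4-ol, enantiomer of 8 | O[C@H]4c5ccc(OCc9ccccc9)c(OCc9ccccc9)c5O[C@@H](c5ccc(OCc9ccccc9)c(OCc9ccccc9)c5)[C@H]4OCc9ccccc9
F3 | step 5 | 4-O-[(1S,4R)-camphanoyl] ester of 8 | O=C(O[C@@H]4c5ccc(OCc9ccccc9)c(OCc9ccccc9)c5O[C@H](c5ccc(OCc9ccccc9)c(OCc9ccccc9)c5)[C@@H]4OCc9ccccc9)[C@@]12CC[C@@](C)(C(=O)O1)C2(C)C
F4 | step 5 | 4-O-[(1S,4R)-camphanoyl] ester of F2 | O=C(O[C@H]4c5ccc(OCc9ccccc9)c(OCc9ccccc9)c5O[C@@H](c5ccc(OCc9ccccc9)c(OCc9ccccc9)c5)[C@H]4OCc9ccccc9)[C@@]12CC[C@@](C)(C(=O)O1)C2(C)C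
F5 | step 12 | 1-(2,3,4-trihydroxy-5-U-phenyl)ethanone | CC(=O)c3cc([C@H]4c5ccc(OCc9ccccc9)c(OCc9ccccc9)c5O[C@H](c5ccc(OCc9ccccc9)c(OCc9ccccc9)c5)[C@@H]4OCc9ccccc9)c(O)c(O)c3O
F6 | step 9 | methyl 2-U-acetate | COC(=O)C[C@H]4c5ccc(OCc9ccccc9)c(OCc9ccccc9)c5O[C@H](c5ccc(OCc9ccccc9)c(OCc9ccccc9)c5)[C@@H]4OCc9ccccc9
F7 | step 9 | 2-U-acetic acid | OC(=O)C[C@H]4c5ccc(OCc9ccccc9)c(OCc9ccccc9)c5O[C@H](c5ccc(OCc9ccccc9)c(OCc9ccccc9)c5)[C@@H]4OCc9ccccc9
F8 | step 9 | 1-(2-U-acetyl)imidazole | O=C(C[C@H]4c5ccc(OCc9ccccc9)c(OCc9ccccc9)c5O[C@H](c5ccc(OCc9ccccc9)c(OCc9ccccc9)c5)[C@@H]4OCc9ccccc9)n1ccnc1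
F9 | step 18 | fully debenzylated flavonol: 3,7,8-trihydroxy-2-(4-hydroxyphenyl)-6-[(2R,3R,4S)-3,7,8-trihydroxy-2-(3,4-dihydroxyphenyl)chroman-4-yl]chromen-4-one | O=c1c(O)c(-c2ccc(O)cc2)oc2c(O)c(O)c(cc12)[C@H]4c5ccc(O)c(O)c5O[C@H](c5ccc(O)c(O)c5)[C@@H]4O
F10 | step 18 | lower-unit (2S,3S,4S) all-cis diastereomer of 27 | Oc1ccc([C@@H]2Oc3c(cc([C@H]4c5ccc(O)c(O)c5O[C@H](c5ccc(O)c(O)c5)[C@@H]4O)c(O)c3O)[C@H](O)[C@@H]2O)cc1
A1 | alternative 1 | protected biflavanoid 8-boronic acid (upper C8 boronic acid, lower 3,4-diol as acetonide) | O(Cc9ccccc9)c1ccc([C@H]2Oc3c(cc([C@H]4c5ccc(OCc9ccccc9)c(B(O)O)c5O[C@H](c5ccc(OCc9ccccc9)c(OCc9ccccc9)c5)[C@@H]4OCc9ccccc9)c(OCc9ccccc9)c3OCc9ccccc9)[C@H]6OC(C)(C)O[C@H]62)cc1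
A2 | alternative 2 | protected upper flavan-3-ol bearing a 5-bromo-2,3,4-tris(benzyloxy)phenyl group at C4 | O(Cc9ccccc9)c6c(OCc9ccccc9)c(OCc9ccccc9)c(Br)cc6[C@H]4c5ccc(OCc9ccccc9)c(OCc9ccccc9)c5O[C@H](c5ccc(OCc9ccccc9)c(OCc9ccccc9)c5)[C@@H]4O
A3 | alternative 3 | all-cis 4-benzyloxy-3-(pinacolboryl) lower unit joined to the protected upper unit | O(Cc9ccccc9)c1ccc([C@H]2Oc3c(cc([C@H]4c5ccc(OCc9ccccc9)c(OCc9ccccc9)c5O[C@H](c5ccc(OCc9ccccc9)c(OCc9ccccc9)c5)[C@@H]4OCc9ccccc9)c(OCc9ccccc9)c3OCc9ccccc9)[C@@H](OCc9ccccc9)[C@H]2B7OC(C)(C)C(C)(C)O7)cc1
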